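Retrosynthetic overview:
- The target is cochliodinol with one vinylogous-acid OH exchanged for OOH, so the last disconnection is C–OOH to C–OMe (addition–elimination by hydroperoxide on the monomethyl ether made in the same flask).
- The quinone ring is the only ring formed. It is cut into two identical ethyl 5-prenylindol-3-ylpyruvate units, joined head-to-tail by a double Claisen condensation that copies the biosynthetic dimerisation of two indolylpyruvate units and gives the ring directly at the quinone oxidation level.
- The keto ester comes from 5-prenylindole by C3 alkylation with a nitrosoalkene, then deoximation.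
- 5-Prenylindole comes from 5-bromoindole by Stille prenylation; both indole rings are bought.

Assumption: the target has no stereocentre and no stereogenic double bond, so it is achiral and needs no stereocontrol; the oxime geometry of 4 and 6 is irrelevant because step 3 destroys it.
Assumption: 2 and 4 are taken as catalogue chemicals.

Step 1
Reactants: 1 5-bromo-1H-indole; 2 tributyl(3-methylbut-2-en-1-yl)stannane
Product: 3 5-(3-methylbut-2-en-1-yl)-1H-indole
Conditions: Pd(PPh3)4 (5 mol %), DMF, 100 °C, argon; aq. KF work-up
Reagents that add atoms: none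
Why: Stille cross-coupling, in which zerovalent palladium inserts into the C5–Br bond, the allyl stannane transmetalates and reductive elimination at the unhindered CH2 terminus gives the linear prenyl arene, the free indole N–H being tolerated.

Step 2
Reactants: 3 5-(3-methylbut-2-en-1-yl)-1H-indole; 4 ethyl 3-bromo-2-(hydroxyimino)propanoate
Product: 6 ethyl 2-(hydroxyimino)-3-[5-(3-methylbut-2-en-1-yl)-1H-indol-3-yl]propanoate, via ethyl 2-nitrosoacrylate 5 (not isolated)
Conditions: Na2CO3 (4 equiv), CH2Cl2, rt, 18 h; 4 (1.3 equiv) added in three portions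
Reagents that add atoms: none
Why: Gilchrist nitrosoalkene alkylation, in which Na2CO3 dehydrobrominates 4 to the electron-poor heterodiene 5, which is trapped at the most nucleophilic indole position (C3) by hetero-Diels–Alder addition and re-aromatising ring opening, while the unactivated prenyl alkene does not compete.

Step 3
Reactants: 6 ethyl 2-(hydroxyimino)-3-[5-(3-methylbut-2-en-1-yl)-1H-indol-3-yl]propanoate
Product: 8 ethyl 3-[5-(3-methylbut-2-en-1-yl)-1H-indol-3-yl]-2-oxopropanoate, via imino ester 7 (not isolated)
Conditions: TiCl3 (2.5 equiv, aq.), NH4OAc buffer (pH about 5), THF/H2O, 0 °C to rt, argon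
Reagents that add atoms: water O
Why: Reductive deoximation with trivalent titanium (Timms–Wildsmith type), in which two one-electron transfers cleave the N–O bond to the N-unsubstituted imine 7, which hydrolyses in the buffered medium to the enol-rich α-keto ester without touching indole, ester or alkene.

Step 4
Reactants: 8 ethyl 3-[5-(3-methylbut-2-en-1-yl)-1H-indol-3-yl]-2-oxopropanoate (two molecules)
Product: 10 cochliodinol, via acyclic Claisen adduct 9 (not isolated)
Conditions: KOt-Bu (1.05 equiv per 8), degassed THF, 0 °C to 65 °C, argon, 12 h; then aq. HCl (1 N), 0 °C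
Reagents that add atoms: none
Why: Proposed new method: complete pre-enolisation of 8 removes every ketone electrophile (shutting down the usual aldol/lactonisation to an isotetronic acid), so on heating the potassium enolate aggregate can only be acylated at carbon by an ester, giving 9 by an intermolecular Claisen condensation and then the six-membered ring by a Dieckmann-type closure of the second enolate carbon onto the remaining ester, each expelled ethoxide being consumed by deprotonating the new 1,3-dicarbonyl position so that the sequence is pulled to the doubly vinylogous dicarboxylate (cochliodinol dianion), which forms directly at the quinone oxidation level and is freed by acid; the closest known reaction type is the head-to-tail double Claisen self-condensation of diethyl succinate to succinylsuccinate, and the step copies the thioester dimerisation of two indolylpyruvate units carried out by NRPS-like quinone synthetases.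

Step 5
Reactants: 10 cochliodinol
Product: 12 hydroperoxycochliodinol, via cochliodinol monomethyl ether 11 (not isolated)
Conditions: TMSCHN2 (1.0 equiv), THF/MeOH (4:1), 0 °C; evaporate; then 30% aq. H2O2 (10 equiv), LiOH (3.5 equiv), THF/H2O (3:1), 0 °C, dark, 1–2 h; cold aq. HCl to pH 3, no reductive quench
Reagents that add atoms: hydrogen peroxide OO
Why: Proposed new method: one acidic quinone OH of 10 is O-methylated by TMSCHN2 as a carboxylic acid would be, and the resulting vinylogous methyl ester 11 undergoes addition–elimination at its OMe-bearing ring carbon with the α-effect nucleophile LiOOH (methoxide is expelled from the β-alkoxy enolate), while the remaining OH is protected as its unreactive vinylogous carboxylate and the product as its peroxy anion; the closest known reaction types are the LiOOH perhydrolysis of esters and imides to peracids and the hydroxide hydrolysis of methoxy bis(indolyl)quinones.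

Compound list
1 | 5-bromo-1H-indole | Brc1ccc2[nH]ccc2c1 | starting material
2 | tributyl(3-methylbut-2-en-1-yl)stannane | CCCC[Sn](CCCC)(CCCC)CC=C(C)C | starting material
3 | 5-(3-methylbut-2-en-1-yl)-1H-indole | CC(C)=CCc1ccc2[nH]ccc2c1 | intermediate
4 | ethyl 3-bromo-2-(hydroxyimino)propanoate | CCOC(=O)C(CBr)=NO | starting material
5 | ethyl 2-nitrosoprop-2-enoate (ethyl 2-nitrosoacrylate) | CCOC(=O)C(=C)N=O | intermediate
6 | ethyl 2-(hydroxyimino)-3-[5-(3-methylbut-2-en-1-yl)-1H-indol-3-yl]propanoate | CCOC(=O)C(Cc1c[nH]c2ccc(CC=C(C)C)cc12)=NO | intermediate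
7 | ethyl 2-imino-3-[5-(3-methylbut-2-en-1-yl)-1H-indol-3-yl]propanoate | CCOC(=O)C(=N)Cc1c[nH]c2ccc(CC=C(C)C)cc12 | intermediate
8 | ethyl 3-[5-(3-methylbut-2-en-1-yl)-1H-indol-3-yl]-2-oxopropanoate | CCOC(=O)C(=O)Cc1c[nH]c2ccc(CC=C(C)C)cc12 | intermediate
9 | ethyl 2,4,5-trioxo-3,6-bis[5-(3-methylbut-2-en-1-yl)-1H-indol-3-yl]hexanoate (enolisable, no defined stereocentre) | CCOC(=O)C(=O)C(c1c[nH]c2ccc(CC=C(C)C)cc12)C(=O)C(=O)Cc1c[nH]c2ccc(CC=C(C)C)cc12 | intermediate
10 | cochliodinol, 2,5-dihydroxy-3,6-bis[5-(3-methylbut-2-en-1-yl)-1H-indol-3-yl]cyclohexa-2,5-diene-1,4-dione | CC(C)=CCc1ccc2[nH]cc(C3=C(O)C(=O)C(c4c[nH]c5ccc(CC=C(C)C)cc45)=C(O)C3=O)c2c1 | intermediate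
11 | cochliodinol monomethyl ether, 2-hydroxy-5-methoxy-3,6-bis[5-(3-methylbut-2-en-1-yl)-1H-indol-3-yl]cyclohexa-2,5-diene-1,4-dione | CC(C)=CCc1ccc2[nH]cc(C3=C(O)C(=O)C(c4c[nH]c5ccc(CC=C(C)C)cc45)=C(OC)C3=O)c2c1 | intermediate
12 | hydroperoxycochliodinol, 2-hydroperoxy-5-hydroxy-3,6-bis[5-(3-methylbut-2-en-1-yl)-1H-indol-3-yl]cyclohexa-2,5-diene-1,4-dione | CC(C)=CCc1ccc2[nH]cc(C3=C(O)C(=O)C(c4c[nH]c5ccc(CC=C(C)C)cc45)=C(OO)C3=O)c2c1 | target

Total step count: 5. Longest linear sequence: 5 (the route is linear; step 4 joins two molecules of the same intermediate).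

Steps most likely to fail, each with one fallback

Step 4 is the riskiest. Two stabilised enolates may not acylate each other. Any keto form present would divert material to the aldol/lactone dimer. The fallback sets out from 3 and gives up the condensation route to the quinone. Two equivalents of 3 are added to 2,3,5,6-tetrabromo-1,4-benzoquinone (Cs2CO3, MeCN, rt) to give 2,5-dibromo-3,6-bis[5-(3-methylbut-2-en-1-yl)-1H-indol-3-yl]cyclohexa-2,5-diene-1,4-dione F1. Its two vinylic bromides are then hydrolysed (NaOH, MeOH/H2O, reflux; then acid), and the route is rejoined at 10.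

Step 5 is second. Displacement of methoxide on the anionic quinone may be slow. Hydroperoxide may instead epoxidise or cleave the ring, and the mono-methylation is only partly selective. The fallback sets out from 10 and uses a vinylogous acid chloride in place of the ether. 1-Chloro-N,N,2-trimethylprop-1-en-1-amine (1.0 equiv, CH2Cl2, 0 °C) converts one OH into Cl under neutral conditions to give 2-chloro-5-hydroxy-3,6-bis[5-(3-methylbut-2-en-1-yl)-1H-indol-3-yl]cyclohexa-2,5-diene-1,4-dione F2. Urea·H2O2 with NaHCO3 (THF/H2O, 0 °C) then displaces the much better leaving group chloride, as in the preparation of peracids from acid chlorides, and the route is rejoined at 12.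

Step 3 is third. The α-keto ester may be over-reduced by trivalent titanium, and the enol-rich product is air-sensitive. The fallback sets out from 3 and bypasses the oxime. Sc(OTf)3-catalysed Friedel–Crafts opening of ethyl oxirane-2-carboxylate at its CH2 terminus by C3 of 3 gives racemic ethyl 2-hydroxy-3-[5-(3-methylbut-2-en-1-yl)-1H-indol-3-yl]propanoate F3. Dess–Martin periodinane oxidation of its secondary alcohol rejoins the route at 8.

Further compounds
F1 | step 4 | 2,5-dibromo-3,6-bis[5-(3-methylbut-2-en-1-yl)-1H-indol-3-yl]cyclohexa-2,5-diene-1,4-dione | CC(C)=CCc1ccc2[nH]cc(C3=C(Br)C(=O)C(c4c[nH]c5ccc(CC=C(C)C)cc45)=C(Br)C3=O)c2c1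
F2 | step 5 | 2-chloro-5-hydroxy-3,6-bis[5-(3-methylbut-2-en-1-yl)-1H-indol-3-yl]cyclohexa-2,5-diene-1,4-dione | CC(C)=CCc1ccc2[nH]cc(C3=C(O)C(=O)C(c4c[nH]c5ccc(CC=C(C)C)cc45)=C(Cl)C3=O)c2c1
F3 | step 3 | ethyl 2-hydroxy-3-[5-(3-methylbut-2-en-1-yl)-1H-indol-3-yl]propanoate (racemic) | CCOC(=O)C(O)Cc1c[nH]c2ccc(CC=C(C)C)cc12
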